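The ten-membered carbocycle is closed last, between C1 and C10 (germacrane numbering: ring C1–C10, ketone C3, alkene C4=C5, lactone on C6/C7, angelate on C8). The step exploits the γ-hydroxy ketone C10(OH)–C1–C2–C3(=O): a photoredox hydrogen-atom-transfer step turns the secondary carbinol C10–H of an open-chain precursor into an α-hydroxyalkyl radical that adds 10-endo to the vinyl ketone terminus C1, giving ring, tertiary alcohol and quaternary stereocentre at once. The precursor is a cis-fused butyrolactone with a (Z)-dienone arm on C6 and a 3-hydroxybutyl arm on C7; its C11 phosphonate builds the lactone, masks the methylene lactone during the radical step and ends as the exocyclic alkene.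

Key step: step 11

Numbering: C11–C13 are the lactone carbons (C12 carbonyl, C13 methylene), C14 is the methyl on C10, C15 the hydroxymethyl carbon on C4.
Remark: 18 is treated as the open γ-hydroxy ketone as drawn; a transannular C3/C10 hemiketal, if it forms, would be its ring-chain tautomer.
Remark: the C10 configuration of 5 is erased in step 11, and (S)-5 is used only to keep intermediates single diastereomers; 12–16 are epimer mixtures at C11, which becomes sp2 in step 12.

Step 1
Reactants: 1 mono-silylated butynediol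
Product: 3 (Z)-iodo allylic alcohol, via cyclic alkenylaluminate 2 (not isolated)
Conditions: Red-Al (NaAlH2(OCH2CH2OMe)2), THF, 0 °C to rt; then I2, −78 to 0 °C
Reagents that add atoms: iodine II
Why: Alkoxide-directed trans-hydroalumination of the propargylic alcohol puts aluminium on the distal alkyne carbon (C4) and hydride trans to it on C5, and iodinolysis with retention gives the (Z)-iodoalkene that fixes the C4=C5 geometry of the target.

Step 2
Reactants: 3 (Z)-iodo allylic alcohol
Product: 4 (Z)-iodo enal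
Conditions: MnO2, CH2Cl2, rt
Reagents that add atoms: none
Why: Allylic oxidation with activated MnO2 should give the β-iodoenal without touching the silyl ether or the alkene geometry.

Step 3
Reactants: 5 (S)-pent-4-yn-2-ol
Product: 6 TES-protected alkynol
Conditions: TESCl, imidazole, CH2Cl2, 0 °C to rt
Reagents that add atoms: chlorotriethylsilane CC[Si](Cl)(CC)CC
Why: Standard silylation protects the C10 hydroxyl as an ether that can later be removed in the presence of the primary TBS ether.

Step 4
Reactants: 6 TES-protected alkynol, 4 (Z)-iodo enal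
Product: 9 bis-allylic alcohol, via alkenylborane 7 (not isolated), via alkenylzinc 8 (not isolated)
Conditions: 6, Cy2BH, toluene, 0 °C to rt; Me2Zn, −78 °C; (−)-MIB (5 mol%), then 4, −20 to 0 °C; aq. NH4Cl
Reagents that add atoms: none
Why: Hydroboration gives the (E)-alkenylborane, boron-to-zinc exchange gives the alkenylzinc, and its (−)-MIB-catalysed 1,2-addition (Oppolzer–Walsh asymmetric alkenylation) to the Si face of the enal should set C6 as the (S)-carbinol, the alkenyl iodide being inert to these reagents.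

Step 5
Reactants: 9 bis-allylic alcohol
Product: 10 erythro epoxy alcohol
Conditions: Ti(OiPr)4 (10 mol%), D-(−)-DIPT (12 mol%), t-BuOOH, 4 Å MS, CH2Cl2, −25 °C
Reagents that add atoms: tert-butyl hydroperoxide CC(C)(C)OO
Why: Sharpless asymmetric epoxidation in the matched pairing (9 is the fast-reacting carbinol enantiomer for the D-tartrate) epoxidises only the electron-rich (E)-C7=C8 alkene and sets C7 and C8, while the iodoalkene is too electron-poor and (Z)-substituted to react.

Step 6
Reactants: 10 erythro epoxy alcohol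
Product: 11 threo epoxy phosphonoacetate
Conditions: (EtO)2P(O)CH2CO2H, PPh3, DIAD, THF, 0 °C to rt
Reagents that add atoms: 2-(diethoxyphosphoryl)acetic acid CCOP(=O)(CC(=O)O)OCC
Why: Mitsunobu esterification inverts C6 by SN2 displacement, so that the acyl tether and the epoxide oxygen become threo, the relationship a cis-lactone needs; SN2′ attack is blocked by the fully substituted C4.

Step 7
Reactants: 11 threo epoxy phosphonoacetate
Product: 12 phosphono lactone alcohol
Conditions: NaH (1.0 equiv), THF, 0 to 45 °C; aq. NH4Cl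
Reagents that add atoms: none
Why: Intramolecular alkylation of the phosphonate-stabilised carbanion by the epoxide (5-exo-tet, the carbon counterpart of the C2-selective opening of 2,3-epoxy alcohol carbamates and of the tandem Michael lactonisation of phosphonoacetate esters) attacks C7 with inversion, which closes the cis γ-lactone, sets C7 and frees the C8 hydroxyl with its epoxide-derived configuration; one equivalent of base leaves the alkoxide protonated by the acidic C11–H, so silyl migration should not occur.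

Step 8
Reactants: 12 phosphono lactone alcohol
Product: 13 angelate
Conditions: angelic acid, 2,4,6-trichlorobenzoyl chloride, Et3N, toluene, rt; then 12, 80 °C
Reagents that add atoms: angelic acid C/C=C(/C)C(=O)O
Why: Yamaguchi-type acylation through the preformed mixed anhydride, run without DMAP, should esterify the secondary C8 alcohol while keeping the (Z)-geometry of the angeloyl group.

Step 9
Reactants: 13 angelate
Product: 14 iodo alcohol
Conditions: PPTS, MeOH/CH2Cl2, 0 °C
Reagents that add atoms: none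
Why: Mild acid-catalysed methanolysis removes the secondary triethylsilyl ether selectively, the primary tert-butyldimethylsilyl ether being far less labile.

Step 10
Reactants: 14 iodo alcohol
Product: 15 seco dienone
Conditions: CO (3 atm), tributyl(vinyl)stannane, Pd2(dba)3 (5 mol%), AsPh3 (20 mol%), THF, 50 °C
Reagents that add atoms: carbon monoxide [C-]#[O+]; tributyl(vinyl)stannane C=C[Sn](CCCC)(CCCC)CCCC
Why: Carbonylative Stille coupling (oxidative addition of the alkenyl iodide to zerovalent palladium, CO insertion, transmetalation from the vinylstannane) should give the cross-conjugated dienone with retention of the (Z)-C4=C5 geometry and tolerates the free secondary alcohol.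

Step 11
Reactants: 15 seco dienone
Product: 16 macrocyclic phosphono lactone
Conditions: Ir[dF(CF3)ppy]2(dtbbpy)PF6 (2 mol%), quinuclidine (20 mol%), Bu4N(H2PO4) (25 mol%), MeCN (1 mM), blue LEDs, rt
Reagents that add atoms: none
Why: Proposed new method: the excited trivalent iridium photocatalyst oxidises quinuclidine to its radical cation, which abstracts the hydridic C10–H of the phosphate-bound secondary alcohol; the nucleophilic α-hydroxyalkyl radical adds to the unsubstituted terminus C1 of the vinyl ketone, and the α-keto radical is reduced by divalent iridium and protonated at C2, so 15 is simply isomerised to 16. The closest known reactions are the intermolecular photoredox/hydrogen-atom-transfer α-C–H alkylation of alcohols with Michael acceptors and the photoredox Giese macrocyclisation of peptides; a ten-membered carbocycle has not been closed this way. The ring closes in the 10-endo-trig mode at high dilution, helped by the cis-lactone and the (Z)-C4=C5 bond, which hold both arms on one side. The new quaternary centre C10 is set under substrate control: the transition state is expected to place the smaller hydroxyl, not the methyl group, syn to the C8 acyloxy group (no syn-pentane clash, possible O–H···O=C contact), which should give (10R). The step needs C1 to win over C5 (6-exo) and over the lactone: C5 is the β-branched end of a twisted angelate-type enone and should react far more slowly than a terminal vinyl ketone, C11 is kept sp3 by the phosphonate so that no methylene lactone is offered, and the single free hydroxyl directs the hydrogen abstraction to C10.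

Step 12
Reactants: 16 macrocyclic phosphono lactone
Product: 17 silyl-protected target
Conditions: aq. CH2O (37%), K2CO3, THF, 0 °C to rt
Reagents that add atoms: formaldehyde C=O
Why: Horner–Wadsworth–Emmons olefination of the α-phosphono lactone with formaldehyde installs the exocyclic methylene C13 and removes the phosphonate and the C11 stereocentre, the reactive aldehyde outcompeting the hindered ring ketone.

Step 13
Reactants: 17 silyl-protected target
Product: 18 CNP0181802.1
Conditions: HF·pyridine, pyridine, THF, 0 °C to rt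
Reagents that add atoms: none
Why: Buffered fluoride desilylation frees the primary allylic C15 alcohol under conditions that should leave the methylene lactone, the enone and the angelate untouched.

Compound list
1 | mono-silylated butynediol: 4-[(tert-butyldimethylsilyl)oxy]but-2-yn-1-ol | OCC#CCO[Si](C)(C)C(C)(C)C | starting material
2 | cyclic alkenylaluminate: sodium 3-{[(tert-butyldimethylsilyl)oxy]methyl}-2,2-bis(2-methoxyethoxy)-2,5-dihydro-1,2-oxaluminol-2-uide | [Na+].COCCO[Al-]1(OCCOC)OCC=C1CO[Si](C)(C)C(C)(C)C | intermediate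
3 | (Z)-iodo allylic alcohol: (2Z)-4-[(tert-butyldimethylsilyl)oxy]-3-iodobut-2-en-1-ol | OC/C=C(\I)CO[Si](C)(C)C(C)(C)C | intermediate
4 | (Z)-iodo enal: (2Z)-4-[(tert-butyldimethylsilyl)oxy]-3-iodobut-2-enal | O=C/C=C(\I)CO[Si](C)(C)C(C)(C)C | intermediate
5 | (2S)-pent-4-yn-2-ol | C[C@H](O)CC#C | starting material
6 | TES-protected alkynol: triethyl{[(2S)-pent-4-yn-2-yl]oxy}silane | C[C@H](O[Si](CC)(CC)CC)CC#C | intermediate
7 | alkenylborane: dicyclohexyl{(1E,4S)-4-[(triethylsilyl)oxy]pent-1-en-1-yl}borane | C[C@H](O[Si](CC)(CC)CC)C/C=C/B(C1CCCCC1)C1CCCCC1 | intermediate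
8 | alkenylzinc: methyl{(1E,4S)-4-[(triethylsilyl)oxy]pent-1-en-1-yl}zinc | C[C@H](O[Si](CC)(CC)CC)C/C=C/[Zn]C | intermediate
9 | bis-allylic alcohol: (2Z,4S,5E,8S)-1-[(tert-butyldimethylsilyl)oxy]-2-iodo-8-[(triethylsilyl)oxy]nona-2,5-dien-4-ol | O[C@H](/C=C(/CO[Si](C)(C)C(C)(C)C)I)/C=C/C[C@H](C)O[Si](CC)(CC)CC | intermediate
10 | erythro epoxy alcohol: (1R,2Z)-4-[(tert-butyldimethylsilyl)oxy]-3-iodo-1-[(2R,3R)-3-{(2S)-2-[(triethylsilyl)oxy]propyl}oxiran-2-yl]but-2-en-1-ol | O[C@H](/C=C(/CO[Si](C)(C)C(C)(C)C)I)[C@H]1O[C@@H]1C[C@H](C)O[Si](CC)(CC)CC | intermediate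
11 | threo epoxy phosphonoacetate: (1S,2Z)-4-[(tert-butyldimethylsilyl)oxy]-3-iodo-1-[(2S,3R)-3-{(2S)-2-[(triethylsilyl)oxy]propyl}oxiran-2-yl]but-2-en-1-yl (diethoxyphosphoryl)acetate | CCOP(=O)(OCC)CC(=O)O[C@@H](/C=C(/CO[Si](C)(C)C(C)(C)C)I)[C@H]1O[C@@H]1C[C@H](C)O[Si](CC)(CC)CC | intermediate
12 | phosphono lactone alcohol: diethyl [(4R,5R)-4-{(1R,3S)-1-hydroxy-3-[(triethylsilyl)oxy]butyl}-5-{(1Z)-3-[(tert-butyldimethylsilyl)oxy]-2-iodoprop-1-en-1-yl}-2-oxooxolan-3-yl]phosphonate, C3 epimers | O=C1O[C@@H](/C=C(/CO[Si](C)(C)C(C)(C)C)I)[C@@H]([C@H](O)C[C@H](C)O[Si](CC)(CC)CC)C1P(=O)(OCC)OCC | intermediate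
13 | angelate: (1R,3S)-1-[(2R,3R)-4-(diethoxyphosphoryl)-2-{(1Z)-3-[(tert-butyldimethylsilyl)oxy]-2-iodoprop-1-en-1-yl}-5-oxooxolan-3-yl]-3-[(triethylsilyl)oxy]butyl (2Z)-2-methylbut-2-enoate | O=C1O[C@@H](/C=C(/CO[Si](C)(C)C(C)(C)C)I)[C@@H]([C@H](OC(=O)/C(C)=C\C)C[C@H](C)O[Si](CC)(CC)CC)C1P(=O)(OCC)OCC | intermediate
14 | iodo alcohol: (1R,3S)-1-[(2R,3R)-4-(diethoxyphosphoryl)-2-{(1Z)-3-[(tert-butyldimethylsilyl)oxy]-2-iodoprop-1-en-1-yl}-5-oxooxolan-3-yl]-3-hydroxybutyl (2Z)-2-methylbut-2-enoate | O=C1O[C@@H](/C=C(/CO[Si](C)(C)C(C)(C)C)I)[C@@H]([C@H](OC(=O)/C(C)=C\C)C[C@H](C)O)C1P(=O)(OCC)OCC | intermediate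
15 | seco dienone: (1R,3S)-1-[(2S,3R)-2-{(1Z)-2-{[(tert-butyldimethylsilyl)oxy]methyl}-3-oxopenta-1,4-dien-1-yl}-4-(diethoxyphosphoryl)-5-oxooxolan-3-yl]-3-hydroxybutyl (2Z)-2-methylbut-2-enoate | O=C1O[C@@H](/C=C(/CO[Si](C)(C)C(C)(C)C)C(=O)C=C)[C@@H]([C@H](OC(=O)/C(C)=C\C)C[C@H](C)O)C1P(=O)(OCC)OCC | intermediate
16 | macrocyclic phosphono lactone: diethyl [(3aR,4R,6R,10Z,11aS)-10-{[(tert-butyldimethylsilyl)oxy]methyl}-6-hydroxy-6-methyl-4-{[(2Z)-2-methylbut-2-enoyl]oxy}-2,9-dioxo-2,3,3a,4,5,6,7,8,9,11a-decahydrocyclodeca[b]furan-3-yl]phosphonate, C3 epimers | CCOP(=O)(OCC)C1C(=O)O[C@H]2/C=C(/CO[Si](C)(C)C(C)(C)C)C(=O)CC[C@@](C)(O)C[C@@H](OC(=O)/C(C)=C\C)[C@@H]12 | intermediate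
17 | silyl-protected target: (3aR,4R,6R,10Z,11aS)-10-{[(tert-butyldimethylsilyl)oxy]methyl}-6-hydroxy-6-methyl-3-methylidene-2,9-dioxo-2,3,3a,4,5,6,7,8,9,11a-decahydrocyclodeca[b]furan-4-yl (2Z)-2-methylbut-2-enoate | C=C1C(=O)O[C@H]2/C=C(/CO[Si](C)(C)C(C)(C)C)C(=O)CC[C@@](C)(O)C[C@@H](OC(=O)/C(C)=C\C)[C@@H]12 | intermediate
18 | CNP0181802.1: (3aR,4R,6R,10Z,11aS)-6-hydroxy-10-(hydroxymethyl)-6-methyl-3-methylidene-2,9-dioxo-2,3,3a,4,5,6,7,8,9,11a-decahydrocyclodeca[b]furan-4-yl (2Z)-2-methylbut-2-enoate | C=C1C(=O)O[C@H]2/C=C(/CO)C(=O)CC[C@@](C)(O)C[C@@H](OC(=O)/C(C)=C\C)[C@@H]12 | target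

Total step count: 13. Longest linear sequence: 12 steps (from 1 through steps 1, 2 and 4 to 13).

Steps most likely to fail

Step 11 (Proposed new method). The radical may be intercepted before the slow ten-membered closure, by 6-exo addition to C5 or by intermolecular oligomerisation, or the ring may close with poor facial selectivity at C10. The fallback uses known chemistry, sets out from 14 and comes back at 16, and moves the ring closure to C3–C4 while still making the C1–C10 bond by the same radical chemistry. The photoredox alcohol α-C–H alkylation would be run intermolecularly on 14 with acrolein as acceptor, which should give the γ-lactol (1R)-1-[(2R,3R)-4-(diethoxyphosphoryl)-2-{(1Z)-3-[(tert-butyldimethylsilyl)oxy]-2-iodoprop-1-en-1-yl}-5-oxooxolan-3-yl]-2-(5-hydroxy-2-methyloxolan-2-yl)ethyl (2Z)-2-methylbut-2-enoate F1 as a mixture at C10. A Nozaki–Hiyama–Kishi reaction of the alkenyl iodide with the open hydroxy-aldehyde form (CrCl2, NiCl2 cat., DMSO, high dilution, divalent chromium in excess) would then give the macrocyclic diol diethyl [(3aR,4R,6R,10Z,11aS)-10-{[(tert-butyldimethylsilyl)oxy]methyl}-6,9-dihydroxy-6-methyl-4-{[(2Z)-2-methylbut-2-enoyl]oxy}-2-oxo-2,3,3a,4,5,6,7,8,9,11a-decahydrocyclodeca[b]furan-3-yl]phosphonate F2, the C10 epimers being separated at this point. MnO2 would oxidise the allylic C3 carbinol and return to 16.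

Step 10. Direct, non-carbonylative coupling may compete, or the divinyl ketone may polymerise or decompose under the warm palladium conditions. The fallback sets out from 14 and comes back at 15. A Nozaki–Hiyama–Kishi addition of the alkenyl iodide to acrolein (CrCl2, NiCl2 cat., DMSO, rt) should give the divinyl carbinol (1R,3S)-1-[(2S,3R)-4-(diethoxyphosphoryl)-2-{(1Z)-3-hydroxy-2-{[(tert-butyldimethylsilyl)oxy]methyl}penta-1,4-dien-1-yl}-5-oxooxolan-3-yl]-3-hydroxybutyl (2Z)-2-methylbut-2-enoate F3. MnO2 at room temperature should oxidise only the doubly allylic carbinol, leaving the saturated C10 alcohol, to give 15.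

Step 6. Configuration at C6 may be lost through SN2′ displacement, elimination, or participation of the neighbouring epoxide in the alkoxyphosphonium intermediate. The fallback sets out from 6 and 4, comes back at 11, and sets C6 directly so that no inversion is needed. Step 4 would be run with (+)-MIB to give the epimeric alcohol (2Z,4R,5E,8S)-1-[(tert-butyldimethylsilyl)oxy]-2-iodo-8-[(triethylsilyl)oxy]nona-2,5-dien-4-ol F4. Reagent-controlled Shi epoxidation (D-fructose-derived ketone, Oxone (2KHSO5·KHSO4·K2SO4), K2CO3 buffer, MeCN/H2O, 0 °C) should then give the threo epoxy alcohol (1S,2Z)-4-[(tert-butyldimethylsilyl)oxy]-3-iodo-1-[(2R,3R)-3-{(2S)-2-[(triethylsilyl)oxy]propyl}oxiran-2-yl]but-2-en-1-ol F5. Carbodiimide esterification with 2-(diethoxyphosphoryl)acetic acid (EDC·HCl, DMAP, CH2Cl2), with retention, would give 11.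

Further compounds
F1 | step 11 | (1R)-1-[(2R,3R)-4-(diethoxyphosphoryl)-2-{(1Z)-3-[(tert-butyldimethylsilyl)oxy]-2-iodoprop-1-en-1-yl}-5-oxooxolan-3-yl]-2-(5-hydroxy-2-methyloxolan-2-yl)ethyl (2Z)-2-methylbut-2-enoate | O=C1O[C@@H](/C=C(/CO[Si](C)(C)C(C)(C)C)I)[C@@H]([C@H](OC(=O)/C(C)=C\C)CC2(C)CCC(O)O2)C1P(=O)(OCC)OCC
F2 | step 11 | diethyl [(3aR,4R,6R,10Z,11aS)-10-{[(tert-butyldimethylsilyl)oxy]methyl}-6,9-dihydroxy-6-methyl-4-{[(2Z)-2-methylbut-2-enoyl]oxy}-2-oxo-2,3,3a,4,5,6,7,8,9,11a-decahydrocyclodeca[b]furan-3-yl]phosphonate | CCOP(=O)(OCC)C1C(=O)O[C@H]2/C=C(/CO[Si](C)(C)C(C)(C)C)C(O)CC[C@@](C)(O)C[C@@H](OC(=O)/C(C)=C\C)[C@@H]12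
F3 | step 10 | (1R,3S)-1-[(2S,3R)-4-(diethoxyphosphoryl)-2-{(1Z)-3-hydroxy-2-{[(tert-butyldimethylsilyl)oxy]methyl}penta-1,4-dien-1-yl}-5-oxooxolan-3-yl]-3-hydroxybutyl (2Z)-2-methylbut-2-enoate | O=C1O[C@@H](/C=C(/CO[Si](C)(C)C(C)(C)C)C(O)C=C)[C@@H]([C@H](OC(=O)/C(C)=C\C)C[C@H](C)O)C1P(=O)(OCC)OCC
F4 | step 6 | (2Z,4R,5E,8S)-1-[(tert-butyldimethylsilyl)oxy]-2-iodo-8-[(triethylsilyl)oxy]nona-2,5-dien-4-ol | O[C@@H](/C=C(/CO[Si](C)(C)C(C)(C)C)I)/C=C/C[C@H](C)O[Si](CC)(CC)CC
F5 | step 6 | (1S,2Z)-4-[(tert-butyldimethylsilyl)oxy]-3-iodo-1-[(2R,3R)-3-{(2S)-2-[(triethylsilyl)oxy]propyl}oxiran-2-yl]but-2-en-1-ol | O[C@@H](/C=C(/CO[Si](C)(C)C(C)(C)C)I)[C@H]1O[C@@H]1C[C@H](C)O[Si](CC)(CC)CC
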